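Ring atoms: C1 (C=O), C2 (pentenyl), C3 (ester chain), C4 (OH), C5 (Br). The cyclopentenone is disconnected as a formal [3+2] along its aldol retron: the β-hydroxy ketone O–C4–C5–C1=O and the cis arrangement of C1 and C4 across the tetrasubstituted ring alkene C2=C3. In one flask an asymmetric Mukaiyama aldol joins an acetate unit (C5–C1) to the aldehyde C4 of a Z-β-iodo enal (C2=C3–C4, both side chains in place), and iodine–magnesium exchange then lets C2 close the ring on the ester C1. Bromine enters last, trans to the C4 silyl ether.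

Key step: step 7

Assumption: the antipode of the binaphthyl Schiff-base ligand is chosen so that the ketene acetal adds to the Si face of the iodo enal (S carbinol); the sense of induction on this substrate is not known in advance and both antipodes are accessible.

Step 1
Reactants: 1 (Z)-pent-2-en-1-ol
Product: 2 (Z)-1-bromopent-2-ene
Conditions: PBr3 (0.4 equiv), pyridine (cat.), Et2O, −10 °C
Reagents that add atoms: phosphorus tribromide, BrP(Br)Br
Why: PBr3 converts the primary allylic alcohol into the bromide by SN2 displacement of the phosphite ester at low temperature, which should keep the Z double bond and avoid allylic transposition.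

Step 2
Reactants: 2 (Z)-1-bromopent-2-ene; 3 prop-2-yn-1-ol
Product: 4 (Z)-oct-5-en-2-yn-1-ol
Conditions: CuI (10 mol%), K2CO3 (2 equiv), Bu4NCl (10 mol%), DMF, 20 °C
Reagents that add atoms: none
Why: The copper acetylide formed from 3 under carbonate/phase-transfer conditions should alkylate at the primary allylic carbon of 2 (SN2 alkynylation of an allylic halide), giving the skipped enyne with the Z alkene intact.

Step 3
Reactants: 4 (Z)-oct-5-en-2-yn-1-ol; 5 8-chlorooctan-1-ol
Product: 8 (2Z,5Z)-2-(8-hydroxyoctyl)-3-iodoocta-2,5-dien-1-ol, via bis-magnesium reagent 6 (not isolated), via oxamagnesacycle 7 (not isolated)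
Conditions: 5 (3 equiv), i-PrMgCl (3 equiv), THF, −20 °C, then Mg turnings, reflux; 4 pre-treated with i-PrMgCl (1 equiv), CuI (10 mol%), THF, 0 to 20 °C; then I2, THF, −40 °C, dark; aq. NH4Cl/Na2S2O3
Reagents that add atoms: iodine, II
Why: Copper-catalysed anti-carbomagnesiation of a propargylic alkoxide delivers the alkyl group to the alkyne carbon next to the carbinol and magnesium to the distal carbon inside a five-membered chelate, so iodinolysis with retention should give the tetrasubstituted iodoalkene with iodine cis to CH2OH, and the alkoxide-bearing Grignard reagent 6 brings the chain without a protecting group.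

Step 4
Reactants: 8 (2Z,5Z)-2-(8-hydroxyoctyl)-3-iodoocta-2,5-dien-1-ol
Product: 9 (9Z,12Z)-9-formyl-10-iodopentadeca-9,12-dienoic acid
Conditions: TEMPO (20 mol%), PhI(OAc)2 (3.3 equiv), MeCN/H2O, 20 °C, dark
Reagents that add atoms: water, O
Why: In this oxoammonium oxidation the saturated primary alcohol should pass through its aldehyde hydrate to the carboxylic acid, while the allylic alcohol should stop at the hindered conjugated aldehyde, which hydrates poorly.

Step 5
Reactants: 9 (9Z,12Z)-9-formyl-10-iodopentadeca-9,12-dienoic acid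
Product: 10 methyl (9Z,12Z)-9-formyl-10-iodopentadeca-9,12-dienoate
Conditions: TMSCHN2 (1.2 equiv), toluene/MeOH, 0 °C
Reagents that add atoms: trimethylsilyldiazomethane, C[Si](C)(C)C=[N+]=[N-]
Why: Diazoalkane esterification methylates the carboxylic acid under neutral conditions and should leave the enal and the alkenyl iodide untouched.

Step 6
Reactants: 11 methyl acetate
Product: 12 1-methoxy-1-(trimethylsilyloxy)ethene
Conditions: LiN(iPr)2 (1.05 equiv), THF/DMPU, −78 °C; TMSCl; distillation
Reagents that add atoms: chlorotrimethylsilane, C[Si](C)(C)Cl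
Why: Kinetic deprotonation of the ester and O-silylation of the lithium enolate in the presence of DMPU should give the silyl ketene acetal (enolate trapping).

Step 7
Reactants: 10 methyl (9Z,12Z)-9-formyl-10-iodopentadeca-9,12-dienoate; 12 1-methoxy-1-(trimethylsilyloxy)ethene
Product: 15 methyl 8-[(5S)-3-oxo-2-[(2Z)-pent-2-en-1-yl]-5-(trimethylsilyloxy)cyclopent-1-en-1-yl]octanoate, via silyl aldol adduct 13 (not isolated), via alkenylmagnesium chloride 14 (not isolated)
Conditions: Ti(OiPr)4 (5 mol%), Schiff-base ligand from 2′-amino-1,1′-binaphthalen-2-ol and 3-bromo-5-tert-butylsalicylaldehyde (5 mol%), 3,5-di-tert-butylsalicylic acid (5 mol%), 12 (1.3 equiv), Et2O, −10 °C; then THF, i-PrMgCl·LiCl (1.2 equiv), −40 to −15 °C; aq. NaHCO3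
Reagents that add atoms: none
Why: The chiral tetravalent titanium Lewis acid activates aldehyde C4 and the silyl ketene acetal adds through C5 to its Si face in an enantioselective Mukaiyama acetate aldol, the silyl group passing to oxygen to leave 13 as its TMS ether; iodine–magnesium exchange with the turbo Grignard reagent then makes C2 nucleophilic and the alkenylmagnesium 14 attacks the neighbouring ester carbonyl C1 in a Parham-type intramolecular acyl substitution, methoxide leaving to give the enone. Both stages are known reaction types, the closest precedents being titanium–Schiff-base-catalysed acetate aldol additions to enals and exchange-triggered cyclisations of halo esters to cyclic ketones. The ring closes in a 5-exo-trig mode because the Z-configured tetrasubstituted C2=C3 bond holds the C2–Mg bond and the C4 arm on the same side. The only new stereocentre, C4, is set in the aldol stage by the catalyst (facial control) and is not touched afterwards. The step needs chemoselectivity for the proximal ester over the remote chain ester and over the product ketone, which intramolecularity, low temperature and a near-stoichiometric amount of exchange reagent should secure, and it needs exchange to outrun addition of i-PrMgCl to the esters, which the low nucleophilicity of this reagent below −15 °C supports.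

Step 8
Reactants: 15 methyl 8-[(5S)-3-oxo-2-[(2Z)-pent-2-en-1-yl]-5-(trimethylsilyloxy)cyclopent-1-en-1-yl]octanoate
Product: 18 methyl 8-[(4S,5R)-4-bromo-5-hydroxy-3-oxo-2-[(2Z)-pent-2-en-1-yl]cyclopent-1-en-1-yl]octanoate, via silyl dienol ether 16 (not isolated), via bromo silyl ether 17 (not isolated)
Conditions: TMSCl (3 equiv), LiN(SiMe3)2 (1.2 equiv), THF, −78 °C; then NBS (1.05 equiv), −78 °C, dark; then 1 M HCl, THF, 0 °C
Reagents that add atoms: N-bromosuccinimide, O=C1CCC(=O)N1Br
Why: Kinetic α′-deprotonation at C5 with in situ silylation should give the cross-conjugated silyl dienol ether 16, NBS should brominate it at C5 on the face opposite the C4 silyloxy group and so set the trans C5 stereocentre (electrophilic bromination of a silyl enol ether), and dilute acid then cleaves the TMS ether.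

Compound list (names use IUPAC locants; the labels C1–C5 in the text use the cyclopentenone numbering defined above)
1 | (Z)-pent-2-en-1-ol | CC/C=C\CO | starting material
2 | (Z)-1-bromopent-2-ene | CC/C=C\CBr | intermediate
3 | prop-2-yn-1-ol | C#CCO | starting material
4 | (Z)-oct-5-en-2-yn-1-ol | CC/C=C\CC#CCO | intermediate
5 | 8-chlorooctan-1-ol | OCCCCCCCCCl | starting material
6 | chloromagnesium 8-(chloromagnesio)octan-1-olate (bis-magnesium reagent) | Cl[Mg]CCCCCCCCO[Mg]Cl | intermediate
7 | cyclic alkenylmagnesium alkoxide (oxamagnesacycle) from anti-addition of 6 to 4; Mg bridges the pentenyl-bearing alkene carbon and the allylic oxygen | CC/C=C\CC1=C(CCCCCCCCO[Mg]Cl)CO[Mg]1 | intermediate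
8 | (2Z,5Z)-2-(8-hydroxyoctyl)-3-iodoocta-2,5-dien-1-ol (iodine cis to CH2OH) | OC/C(CCCCCCCCO)=C(\I)C/C=C\CC | intermediate
9 | (9Z,12Z)-9-formyl-10-iodopentadeca-9,12-dienoic acid | O=C/C(CCCCCCCC(=O)O)=C(\I)C/C=C\CC | intermediate
10 | methyl (9Z,12Z)-9-formyl-10-iodopentadeca-9,12-dienoate (iodine cis to CHO) | O=C/C(CCCCCCCC(=O)OC)=C(\I)C/C=C\CC | intermediate
11 | methyl acetate | COC(C)=O | starting material
12 | 1-methoxy-1-(trimethylsilyloxy)ethene | COC(=C)O[Si](C)(C)C | intermediate
13 | dimethyl (3S)-4-[(1Z,3Z)-1-iodohex-3-en-1-ylidene]-3-(trimethylsilyloxy)dodecanedioate (iodine cis to the silyloxy-bearing carbon) | COC(=O)C[C@H](O[Si](C)(C)C)/C(CCCCCCCC(=O)OC)=C(\I)C/C=C\CC | intermediate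
14 | alkenylmagnesium chloride formed from 13 by iodine–magnesium exchange (MgCl in place of I) | COC(=O)C[C@H](O[Si](C)(C)C)/C(CCCCCCCC(=O)OC)=C(\[Mg]Cl)C/C=C\CC | intermediate
15 | methyl 8-[(5S)-3-oxo-2-[(2Z)-pent-2-en-1-yl]-5-(trimethylsilyloxy)cyclopent-1-en-1-yl]octanoate | CC/C=C\CC1=C(CCCCCCCC(=O)OC)[C@@H](O[Si](C)(C)C)CC1=O | intermediate
16 | methyl 8-[(5S)-2-[(2Z)-pent-2-en-1-yl]-3,5-bis(trimethylsilyloxy)cyclopenta-1,3-dien-1-yl]octanoate | CC/C=C\CC1=C(CCCCCCCC(=O)OC)[C@@H](O[Si](C)(C)C)C=C1O[Si](C)(C)C | intermediate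
17 | methyl 8-[(4S,5R)-4-bromo-3-oxo-2-[(2Z)-pent-2-en-1-yl]-5-(trimethylsilyloxy)cyclopent-1-en-1-yl]octanoate (Br trans to OSiMe3) | CC/C=C\CC1=C(CCCCCCCC(=O)OC)[C@@H](O[Si](C)(C)C)[C@H](Br)C1=O | intermediate
18 | methyl 8-[(4S,5R)-4-bromo-5-hydroxy-3-oxo-2-[(2Z)-pent-2-en-1-yl]cyclopent-1-en-1-yl]octanoate (Br trans to OH) | CC/C=C\CC1=C(CCCCCCCC(=O)OC)[C@@H](O)[C@H](Br)C1=O | target

Total step count: 8. Longest linear sequence: 7 steps (steps 1, 2, 3, 4, 5, 7, 8).

Steps most likely to fail

Step 7. The aldol stage may be slow or poorly face-selective on the hindered, fully substituted enal, and the exchange stage may lose to addition of the Grignard reagent to an ester. The fallback uses known chemistry, makes the two ring bonds one after the other and takes the absolute configuration from an enzymatic resolution. It sets out from 10. Stille coupling with tributyl(1-ethoxyvinyl)stannane (Pd(PPh3)4, CuI, DMF) would give methyl (9Z,12Z)-10-(1-ethoxyethenyl)-9-formylpentadeca-9,12-dienoate F1. Dilute HCl in THF would hydrolyse the enol ether to the Z-ene-dione methyl (9Z,12Z)-10-acetyl-9-formylpentadeca-9,12-dienoate F2. Et3N in THF should close F2 by intramolecular aldol addition of the methyl ketone to the aldehyde, giving racemic methyl 8-[5-hydroxy-3-oxo-2-[(2Z)-pent-2-en-1-yl]cyclopent-1-en-1-yl]octanoate F3. Lipase PS with vinyl acetate should, by the usual empirical rule for secondary alcohols, acetylate the R alcohol to methyl 8-[(5R)-5-acetoxy-3-oxo-2-[(2Z)-pent-2-en-1-yl]cyclopent-1-en-1-yl]octanoate F5 and leave methyl 8-[(5S)-5-hydroxy-3-oxo-2-[(2Z)-pent-2-en-1-yl]cyclopent-1-en-1-yl]octanoate F4. TMSCl and imidazole in CH2Cl2 would convert F4 into 15, where the route is rejoined.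

Step 3. The alkoxide-bearing Grignard reagent may aggregate and add sluggishly, so that base-induced isomerisation of the skipped enyne competes with carbomagnesiation. The fallback replaces the protecting-group-free reagent by a protect–carbometalate–deprotect sequence and sets out from 4. The same copper-catalysed anti-addition, run with the soluble reagent [8-(tert-butyldimethylsilyloxy)octyl]magnesium bromide F6 (from commercial (8-bromooctyloxy)(tert-butyl)dimethylsilane and Mg) and followed by I2, would give (2Z,5Z)-2-[8-(tert-butyldimethylsilyloxy)octyl]-3-iodoocta-2,5-dien-1-ol F7. HF·pyridine in THF would remove the silyl group and return the route at 8.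

Step 8. Electrophilic bromination may overrun after proton exchange between product and enolate, or the enolate may lose the C4 silyloxy group by elimination. The fallback brings bromine in as a nucleophile and sets out from 15. NaN(SiMe3)2 followed by 2-(phenylsulfonyl)-3-phenyloxaziridine would give methyl 8-[(4S,5R)-4-hydroxy-3-oxo-2-[(2Z)-pent-2-en-1-yl]-5-(trimethylsilyloxy)cyclopent-1-en-1-yl]octanoate F8, with the new hydroxyl trans to the silyloxy group. MsCl and Et3N would give methyl 8-[(4S,5R)-4-(methylsulfonyloxy)-3-oxo-2-[(2Z)-pent-2-en-1-yl]-5-(trimethylsilyloxy)cyclopent-1-en-1-yl]octanoate F9. LiBr in acetone should displace the mesylate at the activated α-keto carbon and, through repeated bromide exchange, settle C5 in the more stable trans configuration, which is 17. The acid treatment of step 8 then gives 18.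

Further compounds
F1 | step 7 | methyl (9Z,12Z)-10-(1-ethoxyethenyl)-9-formylpentadeca-9,12-dienoate | O=C/C(CCCCCCCC(=O)OC)=C(\C(OCC)=C)C/C=C\CC
F2 | step 7 | methyl (9Z,12Z)-10-acetyl-9-formylpentadeca-9,12-dienoate | O=C/C(CCCCCCCC(=O)OC)=C(\C(C)=O)C/C=C\CC
F3 | step 7 | racemic methyl 8-[5-hydroxy-3-oxo-2-[(2Z)-pent-2-en-1-yl]cyclopent-1-en-1-yl]octanoate | CC/C=C\CC1=C(CCCCCCCC(=O)OC)C(O)CC1=O
F4 | step 7 | methyl 8-[(5S)-5-hydroxy-3-oxo-2-[(2Z)-pent-2-en-1-yl]cyclopent-1-en-1-yl]octanoate | CC/C=C\CC1=C(CCCCCCCC(=O)OC)[C@@H](O)CC1=O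
F5 | step 7 | methyl 8-[(5R)-5-acetoxy-3-oxo-2-[(2Z)-pent-2-en-1-yl]cyclopent-1-en-1-yl]octanoate | CC/C=C\CC1=C(CCCCCCCC(=O)OC)[C@H](OC(C)=O)CC1=O
F6 | step 3 | [8-(tert-butyldimethylsilyloxy)octyl]magnesium bromide | CC(C)(C)[Si](C)(C)OCCCCCCCC[Mg]Br
F7 | step 3 | (2Z,5Z)-2-[8-(tert-butyldimethylsilyloxy)octyl]-3-iodoocta-2,5-dien-1-ol | OC/C(CCCCCCCCO[Si](C)(C)C(C)(C)C)=C(\I)C/C=C\CC
F8 | step 8 | methyl 8-[(4S,5R)-4-hydroxy-3-oxo-2-[(2Z)-pent-2-en-1-yl]-5-(trimethylsilyloxy)cyclopent-1-en-1-yl]octanoate | CC/C=C\CC1=C(CCCCCCCC(=O)OC)[C@@H](O[Si](C)(C)C)[C@H](O)C1=O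
F9 | step 8 | methyl 8-[(4S,5R)-4-(methylsulfonyloxy)-3-oxo-2-[(2Z)-pent-2-en-1-yl]-5-(trimethylsilyloxy)cyclopent-1-en-1-yl]octanoate | CC/C=C\CC1=C(CCCCCCCC(=O)OC)[C@@H](O[Si](C)(C)C)[C@H](OS(C)(=O)=O)C1=O
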